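The route rests on one bond of the ten-membered ring: C5 of the 5,6-dihydrophenalen-1-one core (the doubly vinylogous α-carbon of the C1 ketone) to the CH(CH3) that lies β to the macrocyclic aryl ketone. That methine, its CH2, the ketone and the free ortho-phenol of the same benzene ring are a latent 2-methylchroman-4-one. The key step opens this chromanone by retro-oxa-Michael reaction and closes the macrocycle by vinylogous Michael addition, exchanging C–O for C–C and setting two stereocentres under control of the C6 methyl centre. The precursor is a tricyclic phenalenone carrying the chromanone as its 7-aryl ether, made by asymmetric Michael addition, aryne acyl-alkylation and Claisen benzannulation.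

Key step: step 10

Remark on locants: the tricycle is numbered as phenalen-1-one (C1 C=O, C3 O, C4 aryl, C5, C6 CH3, C7 O-aryl, C9 OH); "chain methine" is the CH(CH3) of the 3-methyl-1-oxobutane bridge.
Assumption: 22, 24 and 25 are written as the dienone (vinylogous ester or acid) tautomers, as in the target; the naphthalenediol tautomer of 22 would give the same anion in step 10.
Remark: the chromanone C2 centre is racemic and is erased in step 10, so 20, 21 and 22 are epimer pairs at that centre only; 6 and 14 are epimer pairs at the labile C2 of the pentanoate.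

Step 1
Reactants: 1 1,3-dimethoxybenzene; 2 (E)-N-methoxy-N-methylbut-2-enamide
Product: 4 (E)-1-(2,6-dimethoxyphenyl)but-2-en-1-one, via 2-lithio-1,3-dimethoxybenzene 3 (not isolated)
Conditions: n-BuLi, THF, 0 °C to rt; then 2, −78 °C; cold aq. NH4Cl
Reagents that add atoms: none
Why: Directed ortho-metalation occurs at C2 between the two methoxy groups, and the aryllithium acylates the Weinreb amide through a chelate that collapses only on work-up, so the (E)-enone should form without over-addition (Weinreb ketone synthesis).

Step 2
Reactants: 4 (E)-1-(2,6-dimethoxyphenyl)but-2-en-1-one; 5 methyl acetoacetate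
Product: 6 methyl (3R)-2-acetyl-5-(2,6-dimethoxyphenyl)-3-methyl-5-oxopentanoate
Conditions: epi-quinine- or epi-quinidine-derived 3,5-bis(trifluoromethyl)phenyl thiourea (10 mol %), toluene, 25 °C
Reagents that add atoms: none
Why: Bifunctional thiourea–tertiary amine catalysis (asymmetric Michael addition of a β-ketoester to an aryl enone) binds the ketone and delivers the enol to one face of the β-carbon, which should set the methyl-bearing centre as R (the quinine- or quinidine-derived pseudoenantiomer is chosen accordingly), while the centre between the carbonyls is labile and irrelevant.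

Step 3
Reactants: 7 3,5-dimethoxyphenol
Product: 8 2-bromo-3,5-dimethoxyphenol
Conditions: NBS, CH2Cl2, −78 °C to rt
Reagents that add atoms: N-bromosuccinimide O=C1CCC(=O)N1Br
Why: Electrophilic aromatic bromination of the phenol is expected ortho to OH and para to a methoxy group (C2), the alternative C4 being flanked by two methoxy groups; a minor isomer would be removed by chromatography.

Step 4
Reactants: 8 2-bromo-3,5-dimethoxyphenol
Product: 12 3,5-dimethoxy-2-(trimethylsilyl)phenyl trifluoromethanesulfonate, via aryl trimethylsilyl ether 9 (not isolated), via ortho-lithiated silyl ether 10 (not isolated), via lithium 2-silylphenoxide 11 (not isolated)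
Conditions: HMDS, THF, 70 °C, then evaporate; n-BuLi, THF, −100 to −78 °C; Tf2O, −78 °C
Reagents that add atoms: hexamethyldisilazane C[Si](C)(C)N[Si](C)(C)C; trifluoromethanesulfonic anhydride O=S(=O)(OS(=O)(=O)C(F)(F)F)C(F)(F)F
Why: O-Silylation, bromine–lithium exchange and 1,3 O-to-C silyl shift (retro-Brook rearrangement) place the silyl group ortho to the phenoxide, which is triflated to the ortho-silylaryl triflate aryne precursor.

Step 5
Reactants: 6 methyl (3R)-2-acetyl-5-(2,6-dimethoxyphenyl)-3-methyl-5-oxopentanoate; 12 3,5-dimethoxy-2-(trimethylsilyl)phenyl trifluoromethanesulfonate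
Product: 14 methyl (3R)-2-(2-acetyl-3,5-dimethoxyphenyl)-5-(2,6-dimethoxyphenyl)-3-methyl-5-oxopentanoate, via 3,5-dimethoxybenzyne 13 (not isolated)
Conditions: CsF, MeCN, 60 °C
Reagents that add atoms: none
Why: Fluoride releases the aryne, the β-ketoester enolate adds at the aryne carbon remote from the methoxy group, and the aryl anion formed next to that methoxy group attacks the acetyl carbonyl to give a benzocyclobutoxide that fragments, so the arene is inserted into the C–C(O) bond with the acetyl ortho to OMe (aryne acyl-alkylation); the methyl-bearing centre is not involved.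

Step 6
Reactants: 14 methyl (3R)-2-(2-acetyl-3,5-dimethoxyphenyl)-5-(2,6-dimethoxyphenyl)-3-methyl-5-oxopentanoate
Product: 15 4-[(2R)-4-(2,6-dimethoxyphenyl)-4-oxobutan-2-yl]-6,8-dimethoxynaphthalene-1,3-diol
Conditions: LiN(SiMe3)2 (3.5 equiv), THF, −78 to 0 °C; aq. NH4Cl
Reagents that add atoms: none
Why: Kinetic deprotonation gives the methyl ketone enolate, which acylates on the neighbouring ester (intramolecular Claisen condensation, 6-exo-trig), and the diketone aromatises to the naphthalene-1,3-diol, so the side chain sits at C4 without regiochemical ambiguity and its stereocentre is untouched.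

Step 7
Reactants: 16 1-(2-fluoro-6-hydroxyphenyl)ethanone; 17 acetaldehyde
Product: 19 5-fluoro-2-methylchroman-4-one, via (E)-1-(2-fluoro-6-hydroxyphenyl)but-2-en-1-one 18 (not isolated)
Conditions: pyrrolidine (0.5 equiv), MeOH, 60 °C, sealed tube
Reagents that add atoms: none
Why: Pyrrolidine-mediated aldol condensation with acetaldehyde and oxa-Michael closure of the ortho-phenol onto the enone (Kabbe condensation) should give the racemic chromanone, whose stereocentre is erased later.

Step 8
Reactants: 15 4-[(2R)-4-(2,6-dimethoxyphenyl)-4-oxobutan-2-yl]-6,8-dimethoxynaphthalene-1,3-diol; 19 5-fluoro-2-methylchroman-4-one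
Product: 20 5-({4-hydroxy-5,7-dimethoxy-1-[(2R)-4-(2,6-dimethoxyphenyl)-4-oxobutan-2-yl]naphthalen-2-yl}oxy)-2-methylchroman-4-one
Conditions: Cs2CO3 (1.1 equiv), DMSO, 80 °C, Ar
Reagents that add atoms: none
Why: Nucleophilic aromatic substitution of the fluoride ortho to the chromanone carbonyl by the naphthoxide, in which the 3-OH of 15 is the more acidic and accessible one because the 1-OH is held in a peri hydrogen bond to the 8-methoxy oxygen; arylating this oxygen before the acid step also prevents its cyclisation onto the side-chain ketone.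

Step 9
Reactants: 20 5-({4-hydroxy-5,7-dimethoxy-1-[(2R)-4-(2,6-dimethoxyphenyl)-4-oxobutan-2-yl]naphthalen-2-yl}oxy)-2-methylchroman-4-one
Product: 22 5-{[(6R)-4-(2,6-dimethoxyphenyl)-9-hydroxy-3-methoxy-6-methyl-1-oxo-5,6-dihydro-1H-phenalen-7-yl]oxy}-2-methylchroman-4-one, via 1H-phenalene 21 (not isolated)
Conditions: TfOH (10 mol %), 4 Å MS, CH2Cl2, 0 °C; then BCl3 (3 equiv), −78 to 0 °C; aq. NaHCO3
Reagents that add atoms: none
Why: Acid-catalysed intramolecular Friedel–Crafts hydroxyalkylation of the naphthalene peri position (ortho and para to methoxy groups) by the aryl ketone, followed by dehydration, closes the six-membered ring as the 1H-phenalene; BCl3 bound to the free peri hydroxyl then chelates and cleaves only the neighbouring methyl ether, and the peri-diol tautomerises to the vinylogous ester, with no stereocentre formed and the benzylic centre not ionised.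

Step 10
Reactants: 22 5-{[(6R)-4-(2,6-dimethoxyphenyl)-9-hydroxy-3-methoxy-6-methyl-1-oxo-5,6-dihydro-1H-phenalen-7-yl]oxy}-2-methylchroman-4-one
Product: 24 tri-O-methyl macrocycle (the target with OMe at phenalenone C3 and on both oxygens of the C4 aryl group; 5R 6R chain methine S), via ring-opened (E)-enone 23 (not isolated)
Conditions: DBU (2 equiv), degassed DMF (2 mM), 50 °C, Ar; then AcOH
Reagents that add atoms: none
Why: DBU reversibly opens the chromanone by E1cB retro-oxa-Michael reaction to the (E)-2-hydroxyaryl propenyl ketone 23 and also removes the acidic C5–H of the phenalenone, giving a naphtholate-type extended enolate whose soft terminus C5 adds to the enone β-carbon (intramolecular vinylogous Michael addition, 10-endo-trig), so the ten-membered ring closes in the C–C bond-forming event. The closest known reaction types are the base-mediated chromanone/hydroxy-enone equilibration and macrocyclising Michael additions of stabilised enolates. C5 should be set trans to the C6 methyl because that methyl sits pseudo-axial (avoiding the clash with the 7-aryloxy group) and blocks its own face, and this centre remains epimerisable toward the trans-diaxial arrangement the bridge needs. The chain methine is controlled by the (E)-enone geometry inside the tether: with the ketone end held toward the aryl ether, only the face that leaves the methyl on the periphery, away from the C4 aryl group, can reach C5, which corresponds to S, and reversibility of the Michael step lets a mis-set epimer revert. Site selectivity (C5 rather than O1, C2 or C3a of the ambident anion) follows from the reach of the tether and from the fact that only attack through C5 regenerates the conjugated vinylogous ester, and intermolecular addition is suppressed by dilution. The driving force is the exchange of the chromanone ether for a C–C bond plus a chelated ortho-hydroxyaryl ketone, and a mild amidine base is chosen so that C6–H, removable only through a phenalenyl anion, is not touched.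

Step 11
Reactants: 24 tri-O-methyl macrocycle
Product: 25 CNP0225737.1
Conditions: BBr3 (8 equiv), CH2Cl2, −78 to −10 °C; then MeOH, aq. NaHCO3
Reagents that add atoms: none
Why: BBr3 should cleave the two aryl methyl ethers and the vinylogous methyl ester by Lewis acid-assisted SN2 demethylation, while the diaryl ether, the ring C–C bonds and the three stereocentres are not affected at low temperature.

Compound list
1 | 1,3-dimethoxybenzene | COc1cccc(OC)c1 | starting material
2 | (E)-N-methoxy-N-methylbut-2-enamide | C/C=C/C(=O)N(C)OC | starting material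
3 | 2-lithio-1,3-dimethoxybenzene | [Li]c1c(OC)cccc1OC | intermediate
4 | (E)-1-(2,6-dimethoxyphenyl)but-2-en-1-one | C/C=C/C(=O)c1c(OC)cccc1OC | intermediate
5 | methyl acetoacetate | CC(=O)CC(=O)OC | starting material
6 | methyl (3R)-2-acetyl-5-(2,6-dimethoxyphenyl)-3-methyl-5-oxopentanoate | COC(=O)C(C(C)=O)[C@H](C)CC(=O)c1c(OC)cccc1OC | intermediate
7 | 3,5-dimethoxyphenol | COc1cc(O)cc(OC)c1 | starting material
8 | 2-bromo-3,5-dimethoxyphenol | COc1cc(O)c(Br)c(OC)c1 | intermediate
9 | (2-bromo-3,5-dimethoxyphenoxy)trimethylsilane | COc1cc(O[Si](C)(C)C)c(Br)c(OC)c1 | intermediate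
10 | (2-lithio-3,5-dimethoxyphenoxy)trimethylsilane | COc1cc(O[Si](C)(C)C)c([Li])c(OC)c1 | intermediate
11 | lithium 3,5-dimethoxy-2-(trimethylsilyl)phenoxide | COc1cc(O[Li])c([Si](C)(C)C)c(OC)c1 | intermediate
12 | 3,5-dimethoxy-2-(trimethylsilyl)phenyl trifluoromethanesulfonate | COc1cc(OS(=O)(=O)C(F)(F)F)c([Si](C)(C)C)c(OC)c1 | intermediate
13 | 3,5-dimethoxybenzyne | COC1=CC(OC)=CC#C1 | intermediate
14 | methyl (3R)-2-(2-acetyl-3,5-dimethoxyphenyl)-5-(2,6-dimethoxyphenyl)-3-methyl-5-oxopentanoate | COC(=O)C(c1cc(OC)cc(OC)c1C(C)=O)[C@H](C)CC(=O)c1c(OC)cccc1OC | intermediate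
15 | 4-[(2R)-4-(2,6-dimethoxyphenyl)-4-oxobutan-2-yl]-6,8-dimethoxynaphthalene-1,3-diol | C[C@H](CC(=O)c1c(OC)cccc1OC)c1c(O)cc(O)c2c(OC)cc(OC)cc12 | intermediate
16 | 1-(2-fluoro-6-hydroxyphenyl)ethanone | CC(=O)c1c(O)cccc1F | starting material
17 | acetaldehyde | CC=O | starting material
18 | (E)-1-(2-fluoro-6-hydroxyphenyl)but-2-en-1-one | C/C=C/C(=O)c1c(O)cccc1F | intermediate
19 | 5-fluoro-2-methylchroman-4-one (racemic) | CC1CC(=O)c2c(F)cccc2O1 | intermediate
20 | 5-({4-hydroxy-5,7-dimethoxy-1-[(2R)-4-(2,6-dimethoxyphenyl)-4-oxobutan-2-yl]naphthalen-2-yl}oxy)-2-methylchroman-4-one | C[C@H](CC(=O)c1c(OC)cccc1OC)c1c(Oc3cccc4OC(C)CC(=O)c34)cc(O)c2c(OC)cc(OC)cc12 | intermediate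
21 | 5-{[(1R)-3-(2,6-dimethoxyphenyl)-7-hydroxy-4,6-dimethoxy-1-methyl-1H-phenalen-9-yl]oxy}-2-methylchroman-4-one | C[C@@H]1C=C(c2c(OC)cccc2OC)c2c(OC)cc(OC)c3c(O)cc(Oc4cccc5OC(C)CC(=O)c45)c1c23 | intermediate
22 | 5-{[(6R)-4-(2,6-dimethoxyphenyl)-9-hydroxy-3-methoxy-6-methyl-1-oxo-5,6-dihydro-1H-phenalen-7-yl]oxy}-2-methylchroman-4-one | C[C@@H]1CC(c2c(OC)cccc2OC)=C2C(OC)=CC(=O)c3c(O)cc(Oc4cccc5OC(C)CC(=O)c45)c1c23 | intermediate
23 | (6R)-7-{2-[(E)-but-2-enoyl]-3-hydroxyphenoxy}-4-(2,6-dimethoxyphenyl)-9-hydroxy-3-methoxy-6-methyl-5,6-dihydro-1H-phenalen-1-one | C[C@@H]1CC(c2c(OC)cccc2OC)=C2C(OC)=CC(=O)c3c(O)cc(Oc4cccc(O)c4C(=O)/C=C/C)c1c23 | intermediate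
24 | tri-O-methyl macrocycle (target with OMe at phenalenone C3 and on both oxygens of the C4 aryl group; 5R, 6R, chain methine S) | C[C@H]1CC(=O)c2c(O)cccc2Oc2cc(O)c3c4c2[C@H](C)[C@@H]1C(c1c(OC)cccc1OC)=C4C(OC)=CC3=O | intermediate
25 | CNP0225737.1 | C[C@H]1CC(=O)c2c(O)cccc2Oc2cc(O)c3c4c2[C@H](C)[C@@H]1C(c1c(O)cccc1O)=C4C(O)=CC3=O | target

Total step count: 11. Longest linear sequence: 8 steps (1, 2, 5, 6, 8, 9, 10, 11; the aryne branch 3, 4, 5, 6, 8, 9, 10, 11 is equally long).

Steps most likely to fail

Step 10. The chromanone may reopen too slowly or reclose faster than the carbanion adds, the open enone may be consumed by intermolecular addition, or the chain methine may be set with the wrong sense. The fallback closes the ring at the aryl ether bond instead of the C–C bond; it sets out from 15 and comes back at 24. Diol 15 is cyclodehydrated with catalytic TfOH (a transient benzochromene hemiketal should reopen under the acid) to the phenalene diol F1, which BCl3 demethylates at the peri oxygen to the 7,9-dihydroxyphenalenone F2. F2 and chromanone 19 with DBU in DMF undergo the same retro-oxa-Michael and vinylogous Michael sequence intermolecularly, through enone 18, to give the open-chain adduct F3, whose chain-methine epimers interconvert by retro-Michael reaction. Cs2CO3 in DMSO at 90 °C and high dilution then closes the ring by intramolecular nucleophilic aromatic substitution of the fluoride by the C7 oxide, through which only the epimer that can reach should pass, to give 24.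

Step 5. The hindered, α-branched enolate may add to the aryne too slowly, the aryl anion may be intercepted by the remote aryl ketone instead of the acetyl group, or retro-Michael reaction under fluoride may erode the stereocentre. The fallback installs aryl and acetyl groups stepwise; it sets out from 6 and comes back at 14. (3,5-Dimethoxyphenyl)boronic acid and Pb(OAc)4 with catalytic Hg(OAc)2 give (3,5-dimethoxyphenyl)lead triacetate F4, which arylates 6 at the carbon between the carbonyls (pyridine, CHCl3, 40 °C; Pinhey arylation) to the quaternary keto ester F5. NaOMe in MeOH at 0 °C removes the acetyl group by retro-Claisen cleavage to the arylacetate F6, and AcCl with SnCl4 in CH2Cl2 at −40 °C acetylates the dimethoxyphenyl ring ortho to the side chain (Friedel–Crafts acylation) to give 14.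

Step 11. Lewis acid-promoted retro-Michael opening of the macrocycle, or dehydrative closure of a resorcinol hydroxyl onto the vinylogous acid, may occur during demethylation. The fallback deprotects first and cyclises last; it sets out from 22 and comes back at 25. BBr3 demethylates 22 to the tetrahydroxy chromanone precursor F7, and the DBU-mediated retro-oxa-Michael and Michael macrocyclisation of step 10 is then run on this free polyphenol in degassed DMF, so that 25 is the direct product of ring closure and is never exposed to the boron halide.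

Further compounds
F1 | step 10 | (1R)-3-(2,6-dimethoxyphenyl)-4,6-dimethoxy-1-methyl-1H-phenalene-7,9-diol | C[C@@H]1C=C(c2c(OC)cccc2OC)c2c(OC)cc(OC)c3c(O)cc(O)c1c23
F2 | step 10 | (6R)-4-(2,6-dimethoxyphenyl)-7,9-dihydroxy-3-methoxy-6-methyl-5,6-dihydro-1H-phenalen-1-one | C[C@@H]1CC(c2c(OC)cccc2OC)=C2C(OC)=CC(=O)c3c(O)cc(O)c1c23
F3 | step 10 | (5R,6R)-4-(2,6-dimethoxyphenyl)-5-[(2S)-4-(2-fluoro-6-hydroxyphenyl)-4-oxobutan-2-yl]-7,9-dihydroxy-3-methoxy-6-methyl-5,6-dihydro-1H-phenalen-1-one | C[C@@H](CC(=O)c1c(O)cccc1F)[C@H]1C(c2c(OC)cccc2OC)=C2C(OC)=CC(=O)c3c(O)cc(O)c(c23)[C@@H]1C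
F4 | step 5 | (3,5-dimethoxyphenyl)lead triacetate | CC(=O)O[Pb](OC(C)=O)(OC(C)=O)c1cc(OC)cc(OC)c1
F5 | step 5 | methyl (3R)-2-acetyl-2-(3,5-dimethoxyphenyl)-5-(2,6-dimethoxyphenyl)-3-methyl-5-oxopentanoate | COC(=O)C(C(C)=O)(c1cc(OC)cc(OC)c1)[C@H](C)CC(=O)c1c(OC)cccc1OC
F6 | step 5 | methyl (3R)-2-(3,5-dimethoxyphenyl)-5-(2,6-dimethoxyphenyl)-3-methyl-5-oxopentanoate | COC(=O)C(c1cc(OC)cc(OC)c1)[C@H](C)CC(=O)c1c(OC)cccc1OC
F7 | step 11 | 5-{[(6R)-4-(2,6-dihydroxyphenyl)-3,9-dihydroxy-6-methyl-1-oxo-5,6-dihydro-1H-phenalen-7-yl]oxy}-2-methylchroman-4-one | C[C@@H]1CC(c2c(O)cccc2O)=C2C(O)=CC(=O)c3c(O)cc(Oc4cccc5OC(C)CC(=O)c45)c1c23
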